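The route rests on the C3–C4 bond of the 2,2-dimethylchroman, the dihydropyran ring fused to the central benzene ring. Atoms O1–C8a–C4a–C4 are a latent ortho-quinone methide and C3–C2(CH3)2 is isobutene. A hetero-Diels–Alder reaction of a quinone methide released from a phenolic Mannich base therefore closes the pyran ring, forming C4–C3 and O1–C2 together and setting the gem-dimethyl carbon with full regiocontrol. The precursor is an acyclic aminomethylphenol carrying formyl and bromo handles. The aldehyde then becomes one flavone (chalcone, oxidative cyclisation), the bromide becomes a boronate for Suzuki union with an 8-iodoflavone, and hydrogenolysis of five benzyl ethers ends the synthesis.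

Key step: step 2

Remark: the target has no stereocentre and its biaryl axis is flanked by only three small oxygen substituents, so no stereocontrol is planned; 1-[2,4-bis(benzyloxy)-6-hydroxyphenyl]ethanone is taken as a catalogue compound; chroman atoms are numbered O1, C2, C3, C4, C4a, C5 to C8, C8a.

Step 1
Reactants: 1 3-bromo-4-hydroxybenzaldehyde
Product: 2 3-bromo-5-[(dimethylamino)methyl]-4-hydroxybenzaldehyde
Conditions: [CH2=NMe2]I, K2CO3, MeCN, rt
Reagents that add atoms: N,N-dimethylmethyleneiminium iodide, C=[N+](C)C.[I-]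
Why: Mannich-type ortho-aminomethylation, in which the phenoxide of 1 attacks the preformed iminium ion at C5, the only free position ortho to oxygen (para is blocked by the formyl group), while the aldehyde, having no alpha hydrogen, is untouched.

Step 2
Reactants: 2 3-bromo-5-[(dimethylamino)methyl]-4-hydroxybenzaldehyde; 3 isobutene
Product: 5 8-bromo-2,2-dimethylchroman-6-carbaldehyde, via ortho-quinone methide 4 (not isolated)
Conditions: isobutene (excess, condensed), BHT (cat.), PhMe, sealed tube, 170 °C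
Reagents that add atoms: none
Why: The zwitterionic Mannich base 2 (acidic phenol, basic amine) should lose dimethylamine by thermal 1,4-elimination to give ortho-quinone methide 4, whose O=C8a–C4a=C4H2 heterodiene, made electron-poor by the formyl and bromo groups, undergoes an inverse-electron-demand hetero-Diels–Alder reaction with isobutene. The closest known reaction type is the thermal [4+2] trapping of ortho-quinone methides, generated from phenolic Mannich bases or salicyl alcohols, by alkenes to give chromans. The pyran ring closes in a [4+2] cycloaddition mode, C4–C3 and O1–C2 forming in one asynchronous event in which the C–C bond leads. No stereocentre is formed. The step needs regioselectivity and chemoselectivity: the CH2 terminus of isobutene bonds to the exocyclic methylene while oxygen bonds to the carbon that carries both methyl groups and the developing positive charge, so only the 2,2-dimethyl isomer can form, and the excess of alkene together with the reversibility of amine re-addition should channel 4 into the cycloadduct instead of oligomers. Rearomatisation of the benzene ring makes the cycloaddition irreversible.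

Step 3
Reactants: 5 8-bromo-2,2-dimethylchroman-6-carbaldehyde; 6 1-[2,4-bis(benzyloxy)-6-hydroxyphenyl]ethanone
Product: 7 (E)-1-[2,4-bis(benzyloxy)-6-hydroxyphenyl]-3-(8-bromo-2,2-dimethylchroman-6-yl)prop-2-en-1-one
Conditions: KOH (aq.), EtOH/THF, rt
Reagents that add atoms: none
Why: Claisen–Schmidt aldol condensation, in which the acetophenone enolate adds to the non-enolisable aldehyde 5 and E1cB dehydration should give the conjugated E-enone, the chelated ortho-hydroxyl being kept for the next step.

Step 4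
Reactants: 7 (E)-1-[2,4-bis(benzyloxy)-6-hydroxyphenyl]-3-(8-bromo-2,2-dimethylchroman-6-yl)prop-2-en-1-one
Product: 8 5,7-bis(benzyloxy)-2-(8-bromo-2,2-dimethylchroman-6-yl)-4H-chromen-4-one
Conditions: I2 (10 mol%), DMSO, 130 °C
Reagents that add atoms: none
Why: Iodine-catalysed oxidative cyclisation of a 2'-hydroxychalcone (oxa-Michael closure, alpha-iodination and loss of HI, DMSO reoxidising HI to I2) should give the chromone ring, while the benzyl ethers, the aryl bromide and the saturated chroman are expected to survive.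

Step 5
Reactants: 8 5,7-bis(benzyloxy)-2-(8-bromo-2,2-dimethylchroman-6-yl)-4H-chromen-4-one
Product: 9 5,7-bis(benzyloxy)-2-[2,2-dimethyl-8-(4,4,5,5-tetramethyl-1,3,2-dioxaborolan-2-yl)chroman-6-yl]-4H-chromen-4-one
Conditions: B2pin2, PdCl2(dppf) (5 mol%), KOAc, 1,4-dioxane, 90 °C
Reagents that add atoms: bis(pinacolato)diboron, CC1(C)OB(OC1(C)C)B1OC(C)(C)C(C)(C)O1
Why: Miyaura borylation, in which oxidative addition of the aryl bromide to zerovalent palladium, acetate-assisted transmetalation with B2pin2 and reductive elimination should give the aryl pinacol boronate, KOAc being too weak a base to trigger Suzuki homocoupling or to open the chromone.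

Step 6
Reactants: 6 1-[2,4-bis(benzyloxy)-6-hydroxyphenyl]ethanone
Product: 10 1-[4,6-bis(benzyloxy)-2-hydroxy-3-iodophenyl]ethanone
Conditions: BnNMe3 ICl2, NaHCO3, CH2Cl2/MeOH, rt
Reagents that add atoms: benzyltrimethylammonium dichloroiodate, C[N+](C)(C)Cc1ccccc1.Cl[I-]Cl
Why: Electrophilic aromatic iodination directed by the free, chelated phenol to C3, which is ortho to the hydroxyl and the less hindered of the two open ring positions (C5 lies between two benzyloxy groups); this carbon becomes C8 of the flavone.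

Step 7
Reactants: 10 1-[4,6-bis(benzyloxy)-2-hydroxy-3-iodophenyl]ethanone; 11 4-(benzyloxy)benzaldehyde
Product: 12 (E)-1-[4,6-bis(benzyloxy)-2-hydroxy-3-iodophenyl]-3-[4-(benzyloxy)phenyl]prop-2-en-1-one
Conditions: KOH (aq.), EtOH/THF, rt
Reagents that add atoms: none
Why: Claisen–Schmidt aldol condensation as in step 3; the aryl iodide and the benzyl ethers are inert to KOH at room temperature and the E-enone should result.

Step 8
Reactants: 12 (E)-1-[4,6-bis(benzyloxy)-2-hydroxy-3-iodophenyl]-3-[4-(benzyloxy)phenyl]prop-2-en-1-one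
Product: 13 5,7-bis(benzyloxy)-2-[4-(benzyloxy)phenyl]-8-iodo-4H-chromen-4-one
Conditions: I2 (10 mol%), DMSO, 120 °C
Reagents that add atoms: none
Why: Iodine-catalysed oxidative cyclisation as in step 4; only the hydroxyl ortho to iodine can close the pyranone ring, so the iodine ends at C8, and the low standing concentration of HI in DMSO should limit protodeiodination.

Step 9
Reactants: 9 5,7-bis(benzyloxy)-2-[2,2-dimethyl-8-(4,4,5,5-tetramethyl-1,3,2-dioxaborolan-2-yl)chroman-6-yl]-4H-chromen-4-one; 13 5,7-bis(benzyloxy)-2-[4-(benzyloxy)phenyl]-8-iodo-4H-chromen-4-one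
Product: 14 5,7-bis(benzyloxy)-8-{6-[5,7-bis(benzyloxy)-4-oxo-4H-chromen-2-yl]-2,2-dimethylchroman-8-yl}-2-[4-(benzyloxy)phenyl]-4H-chromen-4-one
Conditions: Pd(OAc)2 (5 mol%), SPhos (10 mol%), K3PO4, PhMe/H2O, 100 °C
Reagents that add atoms: none
Why: Suzuki–Miyaura cross-coupling, in which the bulky electron-rich biarylphosphine SPhos should allow oxidative addition to the hindered iodide 13, transmetalation of boronate 9 and reductive elimination to the tri-ortho-substituted biaryl, whose axis carries only small oxygen substituents and is not a stable stereogenic element.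

Step 10
Reactants: 14 5,7-bis(benzyloxy)-8-{6-[5,7-bis(benzyloxy)-4-oxo-4H-chromen-2-yl]-2,2-dimethylchroman-8-yl}-2-[4-(benzyloxy)phenyl]-4H-chromen-4-one
Product: 15 8-[6-(5,7-dihydroxy-4-oxo-4H-chromen-2-yl)-2,2-dimethylchroman-8-yl]-5,7-dihydroxy-2-(4-hydroxyphenyl)-4H-chromen-4-one
Conditions: H2 (1 atm), Pd/C, THF/MeOH, rt
Reagents that add atoms: none
Why: Catalytic hydrogenolysis of the five benzylic C–O bonds on palladium should free all phenols, while the chromone C2=C3 bonds (vinylogous esters) and the saturated chroman ether are expected to stay intact under one atmosphere of hydrogen at room temperature.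

Compound list

1 | 3-bromo-4-hydroxybenzaldehyde | O=Cc1ccc(O)c(Br)c1 | starting material
2 | 3-bromo-5-[(dimethylamino)methyl]-4-hydroxybenzaldehyde | CN(C)Cc1cc(C=O)cc(Br)c1O | intermediate
3 | isobutene (2-methylpropene) | CC(C)=C | starting material
4 | 5-bromo-3-methylidene-4-oxocyclohexa-1,5-diene-1-carbaldehyde (ortho-quinone methide, not isolated) | C=C1C=C(C=O)C=C(Br)C1=O | intermediate
5 | 8-bromo-2,2-dimethylchroman-6-carbaldehyde | CC1(C)CCc2cc(C=O)cc(Br)c2O1 | intermediate
6 | 1-[2,4-bis(benzyloxy)-6-hydroxyphenyl]ethanone | CC(=O)c1c(O)cc(OCc2ccccc2)cc1OCc1ccccc1 | starting material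
7 | (E)-1-[2,4-bis(benzyloxy)-6-hydroxyphenyl]-3-(8-bromo-2,2-dimethylchroman-6-yl)prop-2-en-1-one | CC1(C)CCc2cc(/C=C/C(=O)c3c(O)cc(OCc4ccccc4)cc3OCc3ccccc3)cc(Br)c2O1 | intermediate
8 | 5,7-bis(benzyloxy)-2-(8-bromo-2,2-dimethylchroman-6-yl)-4H-chromen-4-one | CC1(C)CCc2cc(-c3cc(=O)c4c(OCc5ccccc5)cc(OCc5ccccc5)cc4o3)cc(Br)c2O1 | intermediate
9 | 5,7-bis(benzyloxy)-2-[2,2-dimethyl-8-(4,4,5,5-tetramethyl-1,3,2-dioxaborolan-2-yl)chroman-6-yl]-4H-chromen-4-one | CC1(C)CCc2cc(-c3cc(=O)c4c(OCc5ccccc5)cc(OCc5ccccc5)cc4o3)cc(B3OC(C)(C)C(C)(C)O3)c2O1 | intermediate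
10 | 1-[4,6-bis(benzyloxy)-2-hydroxy-3-iodophenyl]ethanone | CC(=O)c1c(O)c(I)c(OCc2ccccc2)cc1OCc1ccccc1 | intermediate
11 | 4-(benzyloxy)benzaldehyde | O=Cc1ccc(OCc2ccccc2)cc1 | starting material
12 | (E)-1-[4,6-bis(benzyloxy)-2-hydroxy-3-iodophenyl]-3-[4-(benzyloxy)phenyl]prop-2-en-1-one | O=C(/C=C/c1ccc(OCc2ccccc2)cc1)c1c(O)c(I)c(OCc2ccccc2)cc1OCc1ccccc1 | intermediate
13 | 5,7-bis(benzyloxy)-2-[4-(benzyloxy)phenyl]-8-iodo-4H-chromen-4-one | O=c1cc(-c2ccc(OCc3ccccc3)cc2)oc2c(I)c(OCc3ccccc3)cc(OCc3ccccc3)c12 | intermediate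
14 | 5,7-bis(benzyloxy)-8-{6-[5,7-bis(benzyloxy)-4-oxo-4H-chromen-2-yl]-2,2-dimethylchroman-8-yl}-2-[4-(benzyloxy)phenyl]-4H-chromen-4-one | CC1(C)CCc2cc(-c3cc(=O)c4c(OCc5ccccc5)cc(OCc5ccccc5)cc4o3)cc(-c3c(OCc4ccccc4)cc(OCc4ccccc4)c4c(=O)cc(-c5ccc(OCc6ccccc6)cc5)oc34)c2O1 | intermediate
15 | 8-[6-(5,7-dihydroxy-4-oxo-4H-chromen-2-yl)-2,2-dimethylchroman-8-yl]-5,7-dihydroxy-2-(4-hydroxyphenyl)-4H-chromen-4-one (CNP0127025.0) | CC1(C)CCc2cc(-c3cc(=O)c4c(O)cc(O)cc4o3)cc(-c3c(O)cc(O)c4c(=O)cc(-c5ccc(O)cc5)oc34)c2O1 | target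

Total step count: 10 steps.
Longest linear sequence: 7 steps (steps 1, 2, 3, 4, 5, 9 and 10, from compound 1 to compound 15); the second branch (steps 6, 7 and 8) joins at step 9.

Steps most likely to fail

Step 2 (key step). The ortho-quinone methide may be consumed by self-condensation or by re-addition of dimethylamine faster than the unactivated gaseous alkene traps it. The fallback sets out from 1 and comes back at 5. It keeps C3–C4 as the ring-closing bond but makes it by ring-closing metathesis. Iodination of 1 (NIS, TsOH cat., MeCN) should give 3-bromo-4-hydroxy-5-iodobenzaldehyde F1. Chemoselective Suzuki vinylation at the iodide (CH2=CHBF3K, PdCl2(dppf), Et3N, n-PrOH, 80 °C) should give 3-bromo-5-ethenyl-4-hydroxybenzaldehyde F2. Palladium-catalysed O-tert-prenylation (tert-butyl 2-methylbut-3-en-2-yl carbonate, Pd(PPh3)4, THF, rt) should give 3-bromo-5-ethenyl-4-[(2-methylbut-3-en-2-yl)oxy]benzaldehyde F3. Ring-closing metathesis (second-generation Grubbs catalyst, CH2Cl2, 40 °C) should give 8-bromo-2,2-dimethyl-2H-chromene-6-carbaldehyde F4. Homogeneous hydrogenation of the C3=C4 double bond (H2, RhCl(PPh3)3, PhH/EtOH, rt), which spares the aryl bromide and the aldehyde, returns 5.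

Step 9. Transmetalation at the hindered positions of two large, poorly soluble flavone partners may be slow, so that protodeboronation and homocoupling take over. The fallback sets out from 5 and 13 and comes back at 14. It moves the biaryl coupling to the aldehyde stage, where the boron partner is small, soluble and usable in excess, and builds flavone unit A afterwards. Miyaura borylation of 5 (B2pin2, PdCl2(dppf), KOAc, 1,4-dioxane, 90 °C) should give 2,2-dimethyl-8-(4,4,5,5-tetramethyl-1,3,2-dioxaborolan-2-yl)chroman-6-carbaldehyde F5. Suzuki coupling of F5 with 13 (Pd(OAc)2, SPhos, K3PO4, PhMe/H2O) should give 8-{5,7-bis(benzyloxy)-2-[4-(benzyloxy)phenyl]-4-oxo-4H-chromen-8-yl}-2,2-dimethylchroman-6-carbaldehyde F6. Claisen–Schmidt condensation of F6 with 6 (KOH, EtOH/THF, rt) should give (E)-1-[2,4-bis(benzyloxy)-6-hydroxyphenyl]-3-(8-{5,7-bis(benzyloxy)-2-[4-(benzyloxy)phenyl]-4-oxo-4H-chromen-8-yl}-2,2-dimethylchroman-6-yl)prop-2-en-1-one F7. Oxidative cyclisation of F7 (I2 cat., DMSO, 130 °C) returns 14.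

Step 10. The two chromone C2=C3 bonds may be over-reduced, or debenzylation may stall as partly deprotected material precipitates on the catalyst. The fallback sets out from 14 and comes back at 15. It replaces hydrogenolysis by Lewis-acid ether cleavage with a cation scavenger (BCl3, pentamethylbenzene, CH2Cl2, −78 °C), in which each benzyl group is transferred to pentamethylbenzene by Friedel–Crafts alkylation before the chroman ether can ionise. No new compound is made (F0).

Further compounds

F1 | step 2 | 3-bromo-4-hydroxy-5-iodobenzaldehyde | O=Cc1cc(Br)c(O)c(I)c1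
F2 | step 2 | 3-bromo-5-ethenyl-4-hydroxybenzaldehyde | C=Cc1cc(C=O)cc(Br)c1O
F3 | step 2 | 3-bromo-5-ethenyl-4-[(2-methylbut-3-en-2-yl)oxy]benzaldehyde | C=Cc1cc(C=O)cc(Br)c1OC(C)(C)C=C
F4 | step 2 | 8-bromo-2,2-dimethyl-2H-chromene-6-carbaldehyde | CC1(C)C=Cc2cc(C=O)cc(Br)c2O1
F5 | step 9 | 2,2-dimethyl-8-(4,4,5,5-tetramethyl-1,3,2-dioxaborolan-2-yl)chroman-6-carbaldehyde | CC1(C)CCc2cc(C=O)cc(B3OC(C)(C)C(C)(C)O3)c2O1
F6 | step 9 | 8-{5,7-bis(benzyloxy)-2-[4-(benzyloxy)phenyl]-4-oxo-4H-chromen-8-yl}-2,2-dimethylchroman-6-carbaldehyde | CC1(C)CCc2cc(C=O)cc(-c3c(OCc4ccccc4)cc(OCc4ccccc4)c4c(=O)cc(-c5ccc(OCc6ccccc6)cc5)oc34)c2O1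
F7 | step 9 | (E)-1-[2,4-bis(benzyloxy)-6-hydroxyphenyl]-3-(8-{5,7-bis(benzyloxy)-2-[4-(benzyloxy)phenyl]-4-oxo-4H-chromen-8-yl}-2,2-dimethylchroman-6-yl)prop-2-en-1-one | CC1(C)CCc2cc(/C=C/C(=O)c3c(O)cc(OCc4ccccc4)cc3OCc3ccccc3)cc(-c3c(OCc4ccccc4)cc(OCc4ccccc4)c4c(=O)cc(-c5ccc(OCc6ccccc6)cc5)oc34)c2O1
F0 | step 10 | none | none
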